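**Assumption (one line):** The configuration is taken exactly as drawn in the target SMILES: rings A and C are (2R,3R), ring B is (2S,3S), and each ring is trans. Enantiopure (S)- and (R)-4-methoxymandelic acid are taken as commercial (or made from D-/L-4-hydroxyphenylglycine).

## Retrosynthetic overview
1. Target ⇐ BBr3 demethylation of the nona-O-methyl all-trans tetramer (26) ⇐ acid equilibration of the three C2 centres of the all-cis tetramer (25).
2. Each cis-2,3-diaryl-dihydrobenzofuran (DHB) ⇐ ionic reduction of a 3-hydroxy-DHB, with hydride delivered anti to the 2-aryl group. That 3-hydroxy-DHB ⇐ 5-exo addition of an aryl-Mg species (from Ar–I) to an α-aryloxy aryl ketone, which forms C3–C3a.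
3. The ketone ⇐ ArMgX + the Weinreb amide of a 4-methoxymandelic acid aryl ether. The C–O bond is made by Mitsunobu from the resorcinol phenol, and each C2 centre comes from the mandelic acid.
4. Rings are closed in the order C (terminal), B, A. Each new ring is attached through its ipso C–Br, so each DHB is a formal (3+2) annulation of a resorcinol ring with a mandelate-derived two-carbon unit. (S)-Acid gives rings A and C, (R)-acid gives ring B.

## Route

**Step 1**
Reactants: 1 (1-bromo-3,5-dimethoxybenzene)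
Product: 2 (1-bromo-2-iodo-3,5-dimethoxybenzene)
Conditions: NIS (1.05 equiv), MeCN, cat. TFA, 0 °C → rt
Reagents that add atoms: N-iodosuccinimide, O=C1CCC(=O)N1I (gives Ar–I)
Why: Electrophilic aromatic iodination goes ortho to Br, ortho to one OMe and para to the other.

**Step 2**
Reactants: 2
Product: 3 (3-bromo-2-iodo-5-methoxyphenol)
Conditions: BBr3 (1.0 equiv), CH2Cl2, −78 → 0 °C; the regioisomeric phenols are separated by chromatography and the one with OH next to I is kept
Reagents that add atoms: none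
Why: Sub-stoichiometric BBr3 mono-O-demethylation gives the differentiated resorcinol phenol needed for the later Mitsunobu and C–Br/C–I handles.

**Step 3**
Reactants: 4 ((S)-4-methoxymandelic acid), 5 (N,O-dimethylhydroxylamine·HCl)
Product: 6 ((S)-Weinreb amide)
Conditions: EDC·HCl, HOBt, iPr2NEt, CH2Cl2, 0 °C → rt
Reagents that add atoms: none (5 is the numbered reactant)
Why: Standard amide coupling keeps the α-stereocentre and supplies the C2 stereocentre for rings A and C.

**Step 4**
Reactants: 7 ((R)-4-methoxymandelic acid), 5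
Product: 8 ((R)-Weinreb amide)
Conditions: EDC·HCl, HOBt, iPr2NEt, CH2Cl2, 0 °C → rt
Reagents that add atoms: none
Why: Same coupling, giving the C2 source for ring B.

**Step 5**
Reactants: 9 (3,5-dimethoxybenzaldehyde)
Product: 10 (2-iodo-3,5-dimethoxybenzaldehyde)
Conditions: NIS, MeCN, cat. TsOH, rt
Reagents that add atoms: N-iodosuccinimide, O=C1CCC(=O)N1I
Why: Iodination goes at C2, which is ortho/para-activated by both OMe groups and is not the deactivated position para to CHO.

**Step 6**
Reactants: 10, 11 (diethyl 4-methoxybenzylphosphonate)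
Product: 12 ((E)-2-iodo-3,5-dimethoxy-1-(4-methoxystyryl)benzene)
Conditions: NaH, THF, 0 °C → rt
Reagents that add atoms: none (11 is the numbered reactant)
Why: Horner–Wadsworth–Emmons olefination gives the E-stilbene and leaves the aryl iodide intact.

**Step 7**
Reactants: 12
Product: 13 ((E)-2-iodo-5-methoxy-3-(4-methoxystyryl)phenol)
Conditions: BBr3 (1.0 equiv), CH2Cl2, −78 → 0 °C; the phenol with OH next to I is isolated
Reagents that add atoms: none
Why: Controlled mono-demethylation (the OMe flanked by iodine is the most accessible) gives the ring-A phenol.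

**Step 8**
Reactants: 3, 6
Product: 14 ((R)-aryl ether Weinreb amide)
Conditions: DIAD, PPh3, THF, 0 °C → rt
Reagents that add atoms: none
Why: Mitsunobu etherification of an acidic halophenol with the α-hydroxy amide inverts the (S) carbinol centre to (R).

**Step 9**
Reactants: 14, 1 (used as 3,5-dimethoxyphenyl-MgBr)
Product: 15 ((R)-α-aryloxy aryl ketone, ring C)
Conditions: 1 + Mg, THF (ArMgBr); then 14, THF, −20 °C → rt
Reagents that add atoms: 3,5-dimethoxyphenylmagnesium bromide, COc1cc(OC)cc([Mg]Br)c1 (the aryl group is retained)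
Why: Weinreb ketone synthesis stops at the ketone through the chelated tetrahedral intermediate, and the C2 centre is carried through untouched.

**Step 10**
Reactants: 15
Product: 16 (3-hydroxy-DHB, C2 as drawn, C3 epimer mixture)
Conditions: i-PrMgCl·LiCl (2.2 equiv), THF, −40 → −20 °C; NH4Cl quench
Reagents that add atoms: none
Why: Mg–I exchange is selective over Ar–Br, and the aryl-Mg adds 5-exo to the ketone to forge C3–C3a and close the ring. The C3 configuration is irrelevant because it is erased in the next step.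

**Step 11**
Reactants: 16
Product: 17 (cis-(2S,3R)-4-bromo-DHB, ring C)
Conditions: Et3SiH (5 equiv), BF3·OEt2 (2 equiv), CH2Cl2, −78 °C
Reagents that add atoms: none
Why: Ionic hydrogenation of the stabilised diaryl C3 cation delivers hydride anti to the 2-aryl group. C3 is set by the C2 centre, and the product is cis.

**Step 12**
Reactants: 3, 8
Product: 18 ((S)-aryl ether Weinreb amide for ring B)
Conditions: DIAD, PPh3, THF, 0 °C → rt
Reagents that add atoms: none
Why: Mitsunobu inversion converts the (R) carbinol of 8 to the (S) ether.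

**Step 13**
Reactants: 17, 18
Product: 19 (ring C–C(=O)–CH(OAr_B)Ar'' ketone)
Conditions: (i) t-BuLi (2.1 equiv), THF, −78 °C; (ii) MgBr2·OEt2; (iii) 18, −78 → 0 °C
Reagents that add atoms: none
Why: Li–Br exchange at the only C–Br of 17, transmetalation to Mg, and Weinreb acylation attach ring B's two-carbon unit at ring C's ipso carbon.

**Step 14**
Reactants: 19
Product: 20 (3-hydroxy-DHB(B), C2 as drawn, C3 epimer mixture)
Conditions: i-PrMgCl·LiCl (2.2 equiv), THF, −40 → −20 °C
Reagents that add atoms: none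
Why: Selective Mg–I exchange followed by 5-exo ketone addition closes ring B and leaves the ring-B C–Br intact.

**Step 15**
Reactants: 20
Product: 21 (cis-(2R,3S)-DHB(B) with ring-B C–Br)
Conditions: Et3SiH, BF3·OEt2, CH2Cl2, −78 °C
Reagents that add atoms: none
Why: Anti-hydride delivery to the C3 cation sets C3 cis to C2; the (R) acid series gives the (2R,3S) cis isomer that epimerises to (2S,3S).

**Step 16**
Reactants: 13, 6
Product: 22 ((R)-aryl ether Weinreb amide, ring A)
Conditions: DIAD, PPh3, THF, 0 °C → rt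
Reagents that add atoms: none
Why: Mitsunobu inversion gives the (R) ether from the (S) acid.

**Step 17**
Reactants: 21, 22
Product: 23 (ring B–C(=O)–CH(OAr_A)Ar'' ketone)
Conditions: (i) t-BuLi (2.1 equiv), THF, −78 °C; (ii) MgBr2·OEt2; (iii) 22, −78 → 0 °C
Reagents that add atoms: none
Why: The only Ar–Br of 21 is converted to ArMgBr, which undergoes Weinreb acylation.

**Step 18**
Reactants: 23
Product: 24 (3-hydroxy-DHB(A), C2 as drawn, C3 epimer mixture)
Conditions: i-PrMgCl·LiCl, THF, −40 → −20 °C
Reagents that add atoms: none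
Why: Mg–I exchange and 5-exo addition close ring A; the styryl alkene is untouched.

**Step 19**
Reactants: 24
Product: 25 (all-cis permethyl tetramer)
Conditions: Et3SiH, BF3·OEt2, CH2Cl2, −78 °C
Reagents that add atoms: none
Why: Ionic hydrogenation sets C3 of ring A cis to C2, again by anti-hydride delivery.

**Step 20**
Reactants: 25
Product: 26 (all-trans nona-O-methyl tetramer)
Conditions: TFA (5 equiv), CH2Cl2, 0 °C → rt; chromatography isolates the all-trans isomer
Reagents that add atoms: none
Why: Reversible heterolysis of each C2–O bond (a p-methoxybenzylic cation) equilibrates C2 to the more stable trans isomer, while C3 keeps the configuration set by the pool-derived C2. This gives A (2R,3R), B (2S,3S) and C (2R,3R).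

**Step 21**
Reactants: 26
Product: 27 (Miyabenol A, target)
Conditions: BBr3 (20 equiv), CH2Cl2, −78 °C → rt; then aqueous workup
Reagents that add atoms: none
Why: BBr3 cleaves all nine aryl methyl ethers, and the DHB C–O bonds and the E-stilbene survive at low temperature.

## Compound list
1 | 1-bromo-3,5-dimethoxybenzene | COc1cc(Br)cc(OC)c1 | starting material
2 | 1-bromo-2-iodo-3,5-dimethoxybenzene | COc1cc(Br)c(I)c(OC)c1 | intermediate
3 | 3-bromo-2-iodo-5-methoxyphenol | Oc1cc(OC)cc(Br)c1I | intermediate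
4 | (S)-4-methoxymandelic acid | OC(=O)[C@@H](O)c1ccc(OC)cc1 | starting material
5 | N,O-dimethylhydroxylamine hydrochloride | CONC.Cl | starting material
6 | (S)-2-hydroxy-N-methoxy-2-(4-methoxyphenyl)-N-methylacetamide | CON(C)C(=O)[C@@H](O)c1ccc(OC)cc1 | intermediate
7 | (R)-4-methoxymandelic acid | OC(=O)[C@H](O)c1ccc(OC)cc1 | starting material
8 | (R)-2-hydroxy-N-methoxy-2-(4-methoxyphenyl)-N-methylacetamide | CON(C)C(=O)[C@H](O)c1ccc(OC)cc1 | intermediate
9 | 3,5-dimethoxybenzaldehyde | COc1cc(OC)cc(C=O)c1 | starting material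
10 | 2-iodo-3,5-dimethoxybenzaldehyde | COc1cc(OC)c(I)c(C=O)c1 | intermediate
11 | diethyl (4-methoxybenzyl)phosphonate | CCOP(=O)(OCC)Cc1ccc(OC)cc1 | starting material
12 | (E)-2-iodo-3,5-dimethoxy-1-(4-methoxystyryl)benzene | COc1ccc(/C=C/c2cc(OC)cc(OC)c2I)cc1 | intermediate
13 | (E)-2-iodo-5-methoxy-3-(4-methoxystyryl)phenol | COc1ccc(/C=C/c2cc(OC)cc(O)c2I)cc1 | intermediate
14 | (R)-2-(3-bromo-2-iodo-5-methoxyphenoxy)-N-methoxy-2-(4-methoxyphenyl)-N-methylacetamide | CON(C)C(=O)[C@H](Oc1cc(OC)cc(Br)c1I)c1ccc(OC)cc1 | intermediate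
15 | (R)-2-(3-bromo-2-iodo-5-methoxyphenoxy)-1-(3,5-dimethoxyphenyl)-2-(4-methoxyphenyl)ethan-1-one | COc1cc(OC)cc(c1)C(=O)[C@H](Oc1cc(OC)cc(Br)c1I)c1ccc(OC)cc1 | intermediate
16 | 4-bromo-3-(3,5-dimethoxyphenyl)-6-methoxy-2-(4-methoxyphenyl)-2,3-dihydrobenzofuran-3-ol (C2 as drawn, C3 epimer mixture) | COc1ccc(cc1)[C@H]2Oc3cc(OC)cc(Br)c3C2(O)c2cc(OC)cc(OC)c2 | intermediate
17 | cis-(2S,3R)-4-bromo-3-(3,5-dimethoxyphenyl)-6-methoxy-2-(4-methoxyphenyl)-2,3-dihydrobenzofuran | Brc1cc(OC)cc2c1[C@@H](c1cc(OC)cc(OC)c1)[C@@H](c1ccc(OC)cc1)O2 | intermediate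
18 | (S)-2-(3-bromo-2-iodo-5-methoxyphenoxy)-N-methoxy-2-(4-methoxyphenyl)-N-methylacetamide | CON(C)C(=O)[C@@H](Oc1cc(OC)cc(Br)c1I)c1ccc(OC)cc1 | intermediate
19 | (S)-α-aryloxy ketone joining the ring-C DHB (17) to the ring-B ether (ring C–C(=O)–CH(OAr_B)Ar'') | O=C(c1cc(OC)cc2c1[C@@H](c1cc(OC)cc(OC)c1)[C@@H](c1ccc(OC)cc1)O2)[C@@H](Oc1cc(OC)cc(Br)c1I)c1ccc(OC)cc1 | intermediate
20 | 3-hydroxy-DHB(B) carrying cis-DHB(C) (C2 as drawn, C3 epimer mixture) | COc1ccc(cc1)[C@@H]1Oc2cc(OC)cc(Br)c2C1(O)c1cc(OC)cc2c1[C@@H](c1cc(OC)cc(OC)c1)[C@@H](c1ccc(OC)cc1)O2 | intermediate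
21 | cis,cis-bis-DHB (ring B cis (2R,3S), ring C cis (2S,3R)) with ring-B C–Br | Brc1cc(OC)cc2c1[C@H](c1cc(OC)cc3c1[C@@H](c1cc(OC)cc(OC)c1)[C@@H](c1ccc(OC)cc1)O3)[C@H](c1ccc(OC)cc1)O2 | intermediate
22 | (R)-aryl ether Weinreb amide of ring A (styryl, ortho-I) | CON(C)C(=O)[C@H](Oc1cc(OC)cc(/C=C/c2ccc(OC)cc2)c1I)c1ccc(OC)cc1 | intermediate
23 | ketone joining the ring-B bis-DHB (21) to the ring-A ether | O=C(c1cc(OC)cc2c1[C@H](c1cc(OC)cc3c1[C@@H](c1cc(OC)cc(OC)c1)[C@@H](c1ccc(OC)cc1)O3)[C@H](c1ccc(OC)cc1)O2)[C@H](Oc1cc(OC)cc(/C=C/c2ccc(OC)cc2)c1I)c1ccc(OC)cc1 | intermediate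
24 | 3-hydroxy-DHB(A) carrying the two cis DHBs (C2 as drawn, C3 epimer mixture) | COc1ccc(/C=C/c2cc(OC)cc3c2C(O)(c2cc(OC)cc4c2[C@H](c2cc(OC)cc5c2[C@@H](c2cc(OC)cc(OC)c2)[C@@H](c2ccc(OC)cc2)O5)[C@H](c2ccc(OC)cc2)O4)[C@@H](c2ccc(OC)cc2)O3)cc1 | intermediate
25 | all-cis nona-O-methyl tetramer | COc1ccc(/C=C/c2cc(OC)cc3c2[C@@H](c2cc(OC)cc4c2[C@H](c2cc(OC)cc5c2[C@@H](c2cc(OC)cc(OC)c2)[C@@H](c2ccc(OC)cc2)O5)[C@H](c2ccc(OC)cc2)O4)[C@@H](c2ccc(OC)cc2)O3)cc1 | intermediate
26 | all-trans nona-O-methyl tetramer | COc1ccc(/C=C/c2cc(OC)cc3c2[C@@H](c2cc(OC)cc4c2[C@H](c2cc(OC)cc5c2[C@@H](c2cc(OC)cc(OC)c2)[C@H](c2ccc(OC)cc2)O5)[C@@H](c2ccc(OC)cc2)O4)[C@H](c2ccc(OC)cc2)O3)cc1 | intermediate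
27 | Miyabenol A | Oc1ccc(/C=C/c2cc(O)cc3c2[C@@H](c2cc(O)cc4c2[C@H](c2cc(O)cc5c2[C@@H](c2cc(O)cc(O)c2)[C@H](c2ccc(O)cc2)O5)[C@@H](c2ccc(O)cc2)O4)[C@H](c2ccc(O)cc2)O3)cc1 | target

## Totals
- Total steps: 21 (including 7 building-block steps: 1–7).
- Longest linear sequence: 14 steps (1 → 2 → 8 → 9 → 10 → 11 → 13 → 14 → 15 → 17 → 18 → 19 → 20 → 21).

## Three steps most likely to fail
1. **Steps 10, 14 and 18 (Mg–I exchange and 5-exo ketone addition).** Each closes a fully substituted tertiary carbinol flanked by ortho-substituted aryl groups, and the α-stereocentre must survive the basic organomagnesium.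
   - Fallback: build each DHB by a trans-selective [4+1] annulation of an o-quinone methide (from the o-hydroxybenzhydrol) with a 4-methoxybenzylsulfonium ylide. For rings B and A, separate the diastereomers from the resident stereocentres. For unit C, resolve the enantiomers by preparative chiral-phase HPLC.
2. **Steps 9, 13 and 17 (hindered Grignard + Weinreb amide carrying ArI/ArBr and an epimerisable α-centre).** Halogen exchange with the aryl iodide or racemisation of the α-aryloxy centre can erode yield and ee.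
   - Fallback: convert the acid partners to S-aryl thioesters and use a Liebeskind–Srogl ketone synthesis (Pd/CuTC) with the corresponding arylboronic acids, which is neutral and epimerisation-free.
3. **Steps 20 and 21 (cis → trans equilibration, then BBr3 global demethylation).** Acid can open the DHB, eliminate to a triarylethylene or protonate the stilbene, and BBr3 can cleave C2–O.
   - Fallback: drop the cis route. Reduce each acyclic ketone (Felkin-type, separating diastereomers), and close each DHB last by intramolecular Mitsunobu at the benzylic alcohol (SN2, inversion, no acid equilibration). Remove the methyl ethers with a milder nucleophilic reagent (LiSPr/HMPA or NaSEt/DMF).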